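**Plan**

1. Labels: ring A = the cyclohexadienone (C1 C=O, C2 benzoyl, C3 OH, C4, C5 OH, C6 gem-diprenyl); C7 = the methylene bridge; ring B = the cyclopentane (C1' carbinol carbon, C2' bearing C7, C3' bearing isopropenyl).
2. Cuts: C1'–CH3; both bonds of C7 (C4–C7 and C7–C2'), so that the bridge is excised as formaldehyde; C3'–isopropenyl; ring A across C4–C5 and C1–C2 (benzoylacetone plus a diprenylmalonate).
3. Forward order: ring A is closed first (dianion acylation, then Claisen condensation); ring B is bought as cyclopentenone and never closed; the two rings are joined through C7 in a three-component Knoevenagel/hetero-Diels–Alder reaction; the C1' methyl group comes last.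
4. Enabling feature: C7 lies between C4, which is flanked by the oxygenated carbons C3 and C5 (at the formaldehyde level a 2-methylene-1,3-dione, the 1-oxadiene O5=C5–C4=C7), and C2', which is α to the oxygenated C1' (at the ketone level an enol ether C1'=C2'). The chain O5–C5–C4–C7–C2'–C1' is therefore a latent dihydropyran, the retron of an inverse-demand hetero-Diels–Alder reaction.
5. Stereochemistry: C3' from the (S)-BINAP ligand of [RhCl((S)-binap)]2 in the conjugate addition; C2' trans to C3' by anti approach in the cycloaddition (also the thermodynamic arrangement α to the ketone); C1' by methyl attack anti to the C2' side chain.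

Key step: step 4

Remark: the β-triketone ring is written throughout as the 3,5-dihydroxycyclohexa-2,4-dien-1-one tautomer in which the target is drawn.

**Route**

Step 1
Reactants: 1 diethyl malonate; 2 prenyl bromide (1-bromo-3-methylbut-2-ene)
Product: 3 diethyl 2,2-bis(3-methylbut-2-en-1-yl)propanedioate
Conditions: NaH (2.2 equiv), 2 (2.2 equiv), THF/DMF, 0 to 20 °C
Reagents that add atoms: none
Why: Twofold malonic ester alkylation (enolate SN2 at the primary allylic bromide) builds the quaternary gem-diprenyl carbon before ring A exists, so its position is unambiguous; no stereocentre is formed.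

Step 2
Reactants: 4 benzoylacetone (1-phenylbutane-1,3-dione); 3
Product: 6 2-benzoyl-3,5-dihydroxy-6,6-bis(3-methylbut-2-en-1-yl)cyclohexa-2,4-dien-1-one, via triketo ester 5 (not isolated)
Conditions: 4, LiN(iPr)2 (3.2 equiv), THF, −78 to 0 °C; then 3, 0 to 50 °C; 1 M HCl work-up at 0 °C
Reagents that add atoms: none
Why: The terminal carbanion of the 1,3-diketone dianion is acylated by one ester group (C4–C5), and the central diketone carbon then closes ring A on the second ester by an intramolecular Claisen (Dieckmann-type) condensation (C1–C2), the polyketide-type cyclisation of a 3,5,7-triketo ester, which is driven by formation of the triketone dianion and aided by the gem-dialkyl effect; no stereocentre is formed.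

Step 3
Reactants: 7 cyclopent-2-en-1-one; 8 isopropenylmagnesium bromide (CH2=C(CH3)MgBr)
Product: 9 (S)-trimethyl{[3-(prop-1-en-2-yl)cyclopent-1-en-1-yl]oxy}silane
Conditions: 8 (1.5 equiv), ZnCl2 (1.5 equiv), THF, 0 °C; then 7, Me3SiCl (1.5 equiv), [RhCl((S)-binap)]2 (3 mol % Rh, from [RhCl(C2H4)2]2 and (S)-BINAP), THF, 20 °C; non-aqueous work-up, bulb-to-bulb distillation
Reagents that add atoms: chlorotrimethylsilane, C[Si](C)(C)Cl
Why: [RhCl((S)-binap)]2-catalysed asymmetric conjugate addition of an sp2-organozinc halide (CH2=C(CH3)ZnCl) in which the chlorosilane silylates the oxa-π-allyl rhodium intermediate, so that the enolate is frozen regiospecifically as the C1'=C2' silyl enol ether, and the C3' stereocentre is set by enantioface selection under the (S)-BINAP ligand, expected to give the (S) configuration by analogy with aryl and alkenyl transfer to cyclopentenone.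

Step 4
Reactants: 6; 10 formaldehyde (charged as paraformaldehyde); 9
Product: 13 2-benzoyl-3,5-dihydroxy-6,6-bis(3-methylbut-2-en-1-yl)-4-{[(1R,5S)-2-oxo-5-(prop-1-en-2-yl)cyclopentyl]methyl}cyclohexa-2,4-dien-1-one, via o-quinone methide 11 (not isolated), via silyl ketal 12 (not isolated)
Conditions: 6, (CH2O)n (3 equiv), ethylenediammonium diacetate (5 mol %), 4 Å molecular sieves, MeCN, 20 °C; then 9 (2 equiv), 20 to 45 °C; then 0.5 M aq. citric acid, THF, 20 °C
Reagents that add atoms: none
Why: Knoevenagel condensation of the C4–H of 6 with formaldehyde gives the 2-methylene-1,3-dione 11, whose O5=C5–C4=C7 unit reacts as an electron-poor 1-oxadiene with the electron-rich C1'=C2' bond of 9 in an inverse-electron-demand hetero-Diels–Alder reaction (or its stepwise Mukaiyama–Michael/ring-closure equivalent) to give the silyl ketal 12, which mild acid hydrolyses to the 1,5-dicarbonyl compound 13. The closest known reaction type is the three-component domino Knoevenagel/hetero-Diels–Alder reaction of cyclic 1,3-dicarbonyl compounds, aldehydes (formaldehyde included) and enol ethers, together with the Knoevenagel generation of such methylene triketones from dearomatised acylphloroglucinols and formaldehyde for capture by alkenes. The only ring closed is the transient cis-fused dihydropyran of 12 (C7–C2' and O5–C1' formed suprafacially on the enol ether in a [4+2] cycloaddition), and it is opened again on hydrolysis, so the step leaves two new C–C bonds at C7 and no new ring. C2' is set by approach of the heterodiene to the face of the cyclopentene anti to the adjacent C3' isopropenyl group, giving the 2',3'-trans ketone, which is also the more stable epimer at this enolisable centre, while the ketal carbon is not retained as a stereocentre. The step needs 11 to choose the enol ether over the isopropenyl and prenyl double bonds and over a second molecule of 6, which should be secured by the much higher nucleophilicity of the silyl enol ether, its use in excess and the prior consumption of 6 by excess formaldehyde; the orientation follows from the polarity of both partners, and either carbonyl flanking C4 leads to the same ketone 13.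

Step 5
Reactants: 13
Product: 14 hypercalin B, 2-benzoyl-3,5-dihydroxy-4-{[(1R,2S,5S)-2-hydroxy-2-methyl-5-(prop-1-en-2-yl)cyclopentyl]methyl}-6,6-bis(3-methylbut-2-en-1-yl)cyclohexa-2,4-dien-1-one
Conditions: MeMgBr (5 equiv), CH2Cl2/Et2O, −78 to −20 °C; sat. aq. NH4Cl
Reagents that add atoms: methylmagnesium bromide, C[Mg]Br
Why: Grignard 1,2-addition to the cyclopentanone, in which the first two equivalents turn the dienol into its MgBr dienolate (inert to the reagent and unable to undergo retro-Michael cleavage) and the methyl group is expected to enter C1' from the face anti to the bulky C2' side chain (steric approach control), which places the hydroxyl cis to C7 as in the target.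

**Compound list**

1 | diethyl malonate | CCOC(=O)CC(=O)OCC | starting material
2 | prenyl bromide (1-bromo-3-methylbut-2-ene) | CC(C)=CCBr | starting material
3 | diethyl 2,2-bis(3-methylbut-2-en-1-yl)propanedioate | CCOC(=O)C(CC=C(C)C)(CC=C(C)C)C(=O)OCC | intermediate
4 | benzoylacetone (1-phenylbutane-1,3-dione) | CC(=O)CC(=O)c1ccccc1 | starting material
5 | ethyl 2,2-bis(3-methylbut-2-en-1-yl)-3,5,7-trioxo-7-phenylheptanoate | CCOC(=O)C(CC=C(C)C)(CC=C(C)C)C(=O)CC(=O)CC(=O)c1ccccc1 | intermediate
6 | 2-benzoyl-3,5-dihydroxy-6,6-bis(3-methylbut-2-en-1-yl)cyclohexa-2,4-dien-1-one | OC1=CC(O)=C(C(=O)c2ccccc2)C(=O)C1(CC=C(C)C)CC=C(C)C | intermediate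
7 | cyclopent-2-en-1-one | O=C1CCC=C1 | starting material
8 | isopropenylmagnesium bromide (CH2=C(CH3)MgBr) | C=C(C)[Mg]Br | starting material
9 | (S)-trimethyl{[3-(prop-1-en-2-yl)cyclopent-1-en-1-yl]oxy}silane | C=C(C)[C@H]1CCC(O[Si](C)(C)C)=C1 | intermediate
10 | formaldehyde (charged as paraformaldehyde) | C=O | starting material
11 | 2-benzoyl-3-hydroxy-4-methylidene-6,6-bis(3-methylbut-2-en-1-yl)cyclohex-2-ene-1,5-dione (o-quinone methide of ring A) | C=C1C(=O)C(CC=C(C)C)(CC=C(C)C)C(=O)C(C(=O)c2ccccc2)=C1O | intermediate
12 | silyl ketal, the hetero-Diels–Alder adduct of 11 and 9: cis-fused dihydropyran O5–C5=C4–C7–C2'–C1', C1' carrying OSiMe3 and O5, isopropenyl at C3' trans to C7 | C=C(C)[C@H]1CC[C@]2(O[Si](C)(C)C)OC3=C(C[C@H]12)C(O)=C(C(=O)c4ccccc4)C(=O)C3(CC=C(C)C)CC=C(C)C | intermediate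
13 | 2-benzoyl-3,5-dihydroxy-6,6-bis(3-methylbut-2-en-1-yl)-4-{[(1R,5S)-2-oxo-5-(prop-1-en-2-yl)cyclopentyl]methyl}cyclohexa-2,4-dien-1-one | C=C(C)[C@H]1CCC(=O)[C@@H]1CC1=C(O)C(CC=C(C)C)(CC=C(C)C)C(=O)C(C(=O)c2ccccc2)=C1O | intermediate
14 | hypercalin B, 2-benzoyl-3,5-dihydroxy-4-{[(1R,2S,5S)-2-hydroxy-2-methyl-5-(prop-1-en-2-yl)cyclopentyl]methyl}-6,6-bis(3-methylbut-2-en-1-yl)cyclohexa-2,4-dien-1-one | C=C(C)[C@H]1CC[C@](C)(O)[C@@H]1CC1=C(O)C(CC=C(C)C)(CC=C(C)C)C(=O)C(C(=O)c2ccccc2)=C1O | target

**Count and risks**

Total step count: 5. Longest linear sequence: 4 steps (steps 1, 2, 4, 5).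

Step 3 may fail through slow transfer of the branched alkenyl group from zinc to rhodium, or through silylation lagging behind, so that the enantiomeric purity or the enolate regiochemistry is eroded. The fallback sets out from 7 and moves the asymmetric step to an enone that already carries ring A. Morita–Baylis–Hillman reaction of 7 with 10 (imidazole, THF/H2O) should give 2-(hydroxymethyl)cyclopent-2-en-1-one F1. Acetylation (Ac2O, pyridine) should give (5-oxocyclopent-1-en-1-yl)methyl acetate F2. DABCO-mediated allylic substitution by the C4 carbon of 6 should give 2-benzoyl-3,5-dihydroxy-6,6-bis(3-methylbut-2-en-1-yl)-4-[(5-oxocyclopent-1-en-1-yl)methyl]cyclohexa-2,4-dien-1-one F3. Conjugate addition of isopropenylboronic acid pinacol ester to F3 (Rh(acac)(C2H4)2 with (S)-BINAP, KOH, dioxane/H2O), which tolerates the dienol as its potassium salt, then sets C3' and, after base equilibration of the enolisable C2' centre, should give 13. The silyl enol ether and the three-component step are bypassed, and the route is rejoined at 13.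

Step 5 may fail through poor facial discrimination (methyl entering syn to C7) or through enolisation of the cyclopentanone by the basic reagent. The fallback sets out from 13 and replaces direct methyl addition by methylene transfer and reduction. Corey–Chaykovsky reaction with dimethylsulfonium methylide (Me3S+ I−, KN(SiMe3)2, THF/DMSO, two extra equivalents for the dienol), a bulkier and less basic carbon nucleophile, should give the spiro-epoxide of 13 at C1' with the epoxide oxygen cis to C7 F4. Hydride opening at the epoxide CH2 with LiBHEt3 should then give 14, where the route is rejoined.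

Step 4 may fail through interception of 11 by unreacted 6 (methylene-bis adduct), self-condensation of 11, or protodesilylation of 9 by the acidic triketone before cycloaddition. The fallback sets out from 9 and makes the two bonds at C7 one after the other by known chemistry. Mannich reaction of 9 with dimethylmethylideneammonium iodide (CH2Cl2) should give (2S,3S)-2-[(dimethylamino)methyl]-3-(prop-1-en-2-yl)cyclopentan-1-one F5. Quaternisation (MeI) and elimination (NaHCO3) should give (R)-2-methylidene-3-(prop-1-en-2-yl)cyclopentan-1-one F6. Michael addition of 6 to F6 (cat. Et3N, THF), with thermodynamic protonation at C2', should then give 13, where the route is rejoined.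

**Further compounds**

F1 | step 3 | 2-(hydroxymethyl)cyclopent-2-en-1-one | O=C1CCC=C1CO
F2 | step 3 | (5-oxocyclopent-1-en-1-yl)methyl acetate | CC(=O)OCC1=CCCC1=O
F3 | step 3 | 2-benzoyl-3,5-dihydroxy-6,6-bis(3-methylbut-2-en-1-yl)-4-[(5-oxocyclopent-1-en-1-yl)methyl]cyclohexa-2,4-dien-1-one | O=C1CCC=C1CC1=C(O)C(CC=C(C)C)(CC=C(C)C)C(=O)C(C(=O)c2ccccc2)=C1O
F4 | step 5 | spiro-epoxide of 13 at C1' (1-oxaspiro[2.4]heptane unit, epoxide oxygen cis to C7) | C=C(C)[C@H]1CC[C@@]2(CO2)[C@@H]1CC1=C(O)C(CC=C(C)C)(CC=C(C)C)C(=O)C(C(=O)c3ccccc3)=C1O
F5 | step 4 | (2S,3S)-2-[(dimethylamino)methyl]-3-(prop-1-en-2-yl)cyclopentan-1-one | C=C(C)[C@H]1CCC(=O)[C@@H]1CN(C)C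
F6 | step 4 | (R)-2-methylidene-3-(prop-1-en-2-yl)cyclopentan-1-one | C=C(C)[C@H]1CCC(=O)C1=C
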